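## The problem

The target 15 is a fully substituted 2,5-dimethoxy-1,4-benzoquinone in which C3 carries an indol-3-yl group and C6, para to it, a 7-(3-methylbut-2-en-1-yl)indol-3-yl group. There is no stereocentre, so the whole difficulty is constitutional. Six contiguous substituted ring carbons must be assembled, and the two aryl groups differ only at a remote position (C7 of one indole), so no electronic bias tells the halves apart and any plan that attaches them to a symmetrical core must rely on stopping half-way. The sensitive groups are the prenyl alkene (acid, electrophilic oxidants), the two free indole N–H/C2 positions (oxidants, acid, acylating agents), the quinone (nucleophiles, reductants) and the two vinylogous ester methoxy groups (aqueous base). The enabling feature is that each aryl-bearing carbon, C3 and C6, lies between two oxygen-bearing carbons, and the oxygen-bearing carbons occur as two adjacent pairs, C1/C2 and C4/C5. The ring is therefore the bis-enol ether of a 3,6-disubstituted cyclohexane-1,2,4,5-tetraone, made of two aryl–C–C(O)–C(O) units (C3–C4–C5 and C6–C1–C2), that is two arylpyruvic acid units joined head to tail through C2–C3 and C5–C6 at exactly the oxidation level of two acylations. A synthesis on this basis has one thing to solve: direction, so that only the cross-dimer forms.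

## Retrosynthesis

**15 to 14.** The two O–CH3 bonds are cut. The dihydroxyquinone 14 is a double vinylogous carboxylic acid, so it can be methylated last under neutral conditions. This keeps the base-labile methoxy groups out of the alkoxide chemistry and lets the ring-forming step end in the stabilised dianion of 14. The forward reaction must methylate O–H and leave both indole N–H groups alone.

**14 to 11 and 9 (key disconnection).** The ring bonds C2–C3 and C5–C6 are cut, which divides 14 into its two three-carbon arylpyruvate units. Cutting the two indole–quinone bonds instead would leave the ring intact and solve none of the substitution problem. The head-to-tail cut removes the whole ring and both oxygen pairs at once, with no redox change. Two free keto esters would dimerise statistically, so the halves get different roles. The unsubstituted half is the keto ester 11, which acts first as a carbon nucleophile through its enolate 12 and later as the ester electrophile. The prenylated half is the arylidene dioxolanone 9, an activated lactone with no acidic C–H that can only be an electrophile until it has been opened. Acylation of 12 by 9 gives the open-chain trioxo ester 13 and uncovers the second enolate, which closes the ring by Dieckmann condensation. The forward reaction needs C-acylation of 12 and the absence of any nucleophilic base while 9 is still present.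

**9 to 4 and 8.** The exocyclic C=C bond is cut in the Wittig sense, giving aldehyde 4 and the stabilised ylide 8. The olefination delivers the prenylated pyruvate unit directly in its masked, electrophile-only form, so no free keto acid of that half is ever handled.

**8 to 7, 6 and 5.** The ylide 8 is released in the flask from the phosphonium salt 7. Cutting the P–C bond leads to the bromide 6, and cutting the C–Br bond leads to commercial 5.

**4 to 2 to 1.** The formyl C–C3 bond is cut (Vilsmeier–Haack formylation of 2), then the C7–CH2 bond (Stille coupling), which leads to commercial 1. The prenyl group is introduced first because every later step is base-mediated or neutral.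

**11 to 10.** The ester C–O bond is cut; the keto acid 10 is commercial.

## Roads not taken

**Alternative 1:** the obvious cut of both indole C3–quinone bonds. Forward: acid-promoted conjugate addition of indole to 2,5-dichloro-1,4-benzoquinone with re-oxidation gives 2,5-dichloro-3-(1H-indol-3-yl)cyclohexa-2,5-diene-1,4-dione A1; the addition is repeated with 2, and methoxide displaces both chlorides. This is comparable in length. It was set aside because it decorates a bought ring: each C–C bond costs one oxidation, the two chlorines are placeholders, and the prenyl group meets Brønsted acid and a quinone oxidant twice. The chosen plan is redox-neutral and halogen-free, and it takes both oxygen pairs and the para relationship from the building blocks.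

**Alternative 2:** cut C2–C3 and C1–C6, removing one oxalyl pair. Forward: double Claisen condensation of 1-(1H-indol-3-yl)-4-[7-(3-methylbut-2-en-1-yl)-1H-indol-3-yl]butane-2,3-dione A2 with dimethyl oxalate. The ring closure is attractive because the symmetrical oxalate makes regiochemistry irrelevant. A2 itself is the problem:
- indol-3-ylmethyl carbanion equivalents for a stepwise 1,2-diketone synthesis are not available;
- a four-carbon bis-electrophile, after the first indole alkylation, cyclises onto C2 of that indole to a six-membered ring;
- oxidising an alkene, alkyne or diol to the diketone has to compete with two indoles and the prenyl group.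

Making A2 would cost more steps than the whole chosen route, which uses the same acylation logic with two units that each come from an aldehyde or a commercial acid.

**Alternative 3:** a ring made from another ring. Forward: thermal ring expansion of 4-hydroxy-2-methoxy-4-({7-(3-methylbut-2-en-1-yl)-1-[tri(propan-2-yl)silyl]-1H-indol-3-yl}ethynyl)-3-{1-[tri(propan-2-yl)silyl]-1H-indol-3-yl}cyclobut-2-en-1-one A3, built from dimethyl squarate and two N-silylated indolyl lithium reagents. Electrocyclic opening to an enynylketene and ring closure give quinone A4 with fixed regiochemistry. A4 carries hydrogen where the second methoxy group belongs, so an oxidative methoxylation and two desilylations must follow on a quinone. Both indoles need N-protection and organolithium chemistry, the sequence exceeds ten steps, and the four contiguous oxygens of squarate do not match the two separated oxygen pairs of 15. The chosen plan needs no protecting group.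

Key step: step 7

Remark on the chemistry: 15 has no stereocentre. Compounds 11, 13 and 14 are drawn in one tautomeric form each. The Z geometry drawn for 9 is lost in step 7, so an E/Z mixture would serve equally.

## Steps

Step 1
Reactants: 1 7-bromo-1H-indole
Product: 2 7-(3-methylbut-2-en-1-yl)-1H-indole
Conditions: Bu3SnCH2CH=CMe2, Pd(PPh3)4 (cat.), DMF, 100 °C
Reagents that add atoms: tributyl(3-methylbut-2-en-1-yl)stannane, CC(C)=CC[Sn](CCCC)(CCCC)CCCC
Why: Stille coupling; zerovalent palladium inserts into the C7–Br bond without N-protection, and the allylpalladium intermediate equilibrates to the less hindered primary σ-isomer before reductive elimination, which should give the linear prenyl group.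

Step 2
Reactants: 2 7-(3-methylbut-2-en-1-yl)-1H-indole
Product: 4 7-(3-methylbut-2-en-1-yl)-1H-indole-3-carbaldehyde, via iminium chloride 3 (not isolated)
Conditions: POCl3, DMF, 0 °C to rt; then 2 M NaOH, rt
Reagents that add atoms: N,N-dimethylformamide, CN(C)C=O; water, O
Why: Vilsmeier–Haack formylation; the chloroiminium ion attacks the most nucleophilic position, C3, and the iminium salt 3 is hydrolysed on basic work-up; the isolated trisubstituted alkene is too electron-poor for this weak electrophile at these temperatures.

Step 3
Reactants: 5 2,2-dimethyl-1,3-dioxolan-4-one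
Product: 6 5-bromo-2,2-dimethyl-1,3-dioxolan-4-one (racemic)
Conditions: NBS, AIBN (cat.), PhCF3, 80 °C
Reagents that add atoms: N-bromosuccinimide, O=C1CCC(=O)N1Br
Why: Wohl–Ziegler-type radical bromination; the only C–H bonds flanked by a ring oxygen and the lactone carbonyl give a captodatively stabilised radical, so monobromination at C5 is expected; the new stereocentre is racemic and is erased in step 5.

Step 4
Reactants: 6 5-bromo-2,2-dimethyl-1,3-dioxolan-4-one
Product: 7 (2,2-dimethyl-5-oxo-1,3-dioxolan-4-yl)triphenylphosphonium bromide (racemic)
Conditions: PPh3, toluene, rt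
Reagents that add atoms: triphenylphosphine, c1ccc(cc1)P(c1ccccc1)c1ccccc1
Why: Quaternisation of the phosphine by the activated α-bromo lactone (SN2); the salt should precipitate and serve as a storable ylide precursor.

Step 5
Reactants: 4 7-(3-methylbut-2-en-1-yl)-1H-indole-3-carbaldehyde; 7 (2,2-dimethyl-5-oxo-1,3-dioxolan-4-yl)triphenylphosphonium bromide
Product: 9 (5Z)-2,2-dimethyl-5-{[7-(3-methylbut-2-en-1-yl)-1H-indol-3-yl]methylidene}-1,3-dioxolan-4-one, via phosphorus ylide 8 (not isolated)
Conditions: DABCO, toluene, 110 °C
Reagents that add atoms: none
Why: Wittig olefination with a lactone-stabilised ylide set free by the amine; ylides of this type condense with aromatic aldehydes to (Z)-5-arylidene-1,3-dioxolan-4-ones, heating compensates for the low electrophilicity of the vinylogous formamide 4, and no base strong enough to deprotonate N–H is present.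

Step 6
Reactants: 10 3-(1H-indol-3-yl)-2-oxopropanoic acid
Product: 11 methyl 3-(1H-indol-3-yl)-2-oxopropanoate
Conditions: Me3SiCHN2, MeOH/toluene, 0 °C
Reagents that add atoms: trimethylsilyldiazomethane, C[Si](C)(C)C=[N+]=[N-]
Why: Esterification with a diazoalkane; only the carboxylic acid is acidic enough to protonate the reagent quickly, so the ester forms under neutral conditions at 0 °C and the sensitive keto acid is not exposed to acid or base.

Step 7
Reactants: 11 methyl 3-(1H-indol-3-yl)-2-oxopropanoate; 9 (5Z)-2,2-dimethyl-5-{[7-(3-methylbut-2-en-1-yl)-1H-indol-3-yl]methylidene}-1,3-dioxolan-4-one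
Product: 14 2,5-dihydroxy-3-(1H-indol-3-yl)-6-[7-(3-methylbut-2-en-1-yl)-1H-indol-3-yl]cyclohexa-2,5-diene-1,4-dione, via lithium enolate 12 (not isolated), via trioxohexanoate 13 (not isolated)
Conditions: LiN(SiMe3)2 (1 equiv per 11), THF, −78 °C; 9, −78 °C to rt; then NaOMe, MeOH, 50 °C; 1 M HCl, 0 °C
Reagents that add atoms: none
Why: Proposed new method: the chelated lithium enolate 12 attacks the lactone carbonyl of 9, an activated acyl donor that has no acidic C–H and so can act only as the electrophile; collapse of the tetrahedral intermediate expels the ketal oxygen, acetone is lost and the ketone enolate of the second half is uncovered in the same event, giving 13 after internal proton transfer (crossed Claisen condensation). Methoxide then re-forms the C6 enolate of 13 (hexanoate numbering), which acylates the C1 methyl ester in a 6-(enolendo)-exo-trig Dieckmann closure, and loss of methoxide with enolisation gives the dianion of 14. The closest known reaction types are the C-acylation of ester enolates by 5-arylidene-1,3-dioxolan-4-ones (which ends in tetronic acids by O-cyclisation) and the alkoxide-induced head-to-tail self-condensation of α-keto esters to 3,6-disubstituted 2,5-dihydroxy-1,4-benzoquinones; the step is their crossed combination and has not been shown with an α-keto ester enolate as the nucleophile. No stereocentre is formed. Cross- over self-condensation is secured because 9 cannot become a nucleophile before it is opened, while the ester of fully enolised 11 is a poor electrophile for its own anion. The 1,4-relationship of the two indoles follows from the head-to-tail connectivity (new bonds C2–C3 and C5–C6 of 14) and cannot be scrambled. C- versus O-selectivity is thermodynamic: an O-acyl enol ester formed in the first stage is still an acyl donor towards 12 and should drain to the more stable triacylmethanide of 13, and the six-membered enol lactone that O-cyclisation of 13 would give is reopened by methoxide and drains to the dianion of 14, a doubly vinylogous carboxylate. One equivalent of base per 11 leaves both indole N–H groups protonated, and methoxide is added only after 9 is consumed because it would open 9 to a second free keto ester and make the dimerisation statistical.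

Step 8
Reactants: 14 2,5-dihydroxy-3-(1H-indol-3-yl)-6-[7-(3-methylbut-2-en-1-yl)-1H-indol-3-yl]cyclohexa-2,5-diene-1,4-dione
Product: 15 3-(1H-indol-3-yl)-2,5-dimethoxy-6-[7-(3-methylbut-2-en-1-yl)-1H-indol-3-yl]cyclohexa-2,5-diene-1,4-dione
Conditions: Me3SiCHN2, MeOH/CH2Cl2, 0 °C to rt
Reagents that add atoms: trimethylsilyldiazomethane, C[Si](C)(C)C=[N+]=[N-]
Why: O-Methylation of a vinylogous carboxylic acid by a diazoalkane; both hydroxy groups of 14 are acidic enough to protonate the reagent while the indole N–H groups are not, the tetrasubstituted quinone double bonds resist dipolar cycloaddition, and alkylation on the oxygens that preserve the para-quinone should give the 2,5-dimethoxy compound 15.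

## Compound list

1 | 7-bromo-1H-indole | Brc1cccc2cc[nH]c12 | starting material
2 | 7-(3-methylbut-2-en-1-yl)-1H-indole | CC(C)=CCc1cccc2cc[nH]c12 | intermediate
3 | N,N-dimethyl-1-[7-(3-methylbut-2-en-1-yl)-1H-indol-3-yl]methaniminium chloride | C[N+](C)=Cc1c[nH]c2c(CC=C(C)C)cccc12.[Cl-] | intermediate
4 | 7-(3-methylbut-2-en-1-yl)-1H-indole-3-carbaldehyde | O=Cc1c[nH]c2c(CC=C(C)C)cccc12 | intermediate
5 | 2,2-dimethyl-1,3-dioxolan-4-one | CC1(C)OCC(=O)O1 | starting material
6 | 5-bromo-2,2-dimethyl-1,3-dioxolan-4-one (racemic) | CC1(C)OC(Br)C(=O)O1 | intermediate
7 | (2,2-dimethyl-5-oxo-1,3-dioxolan-4-yl)triphenylphosphonium bromide (racemic) | CC1(C)OC(C(=O)O1)[P+](c1ccccc1)(c1ccccc1)c1ccccc1.[Br-] | intermediate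
8 | 2,2-dimethyl-5-(triphenyl-λ5-phosphanylidene)-1,3-dioxolan-4-one | CC1(C)OC(=O)C(O1)=P(c1ccccc1)(c1ccccc1)c1ccccc1 | intermediate
9 | (5Z)-2,2-dimethyl-5-{[7-(3-methylbut-2-en-1-yl)-1H-indol-3-yl]methylidene}-1,3-dioxolan-4-one | CC1(C)OC(=O)/C(O1)=C/c1c[nH]c2c(CC=C(C)C)cccc12 | intermediate
10 | 3-(1H-indol-3-yl)-2-oxopropanoic acid | OC(=O)C(=O)Cc1c[nH]c2ccccc12 | starting material
11 | methyl 3-(1H-indol-3-yl)-2-oxopropanoate | COC(=O)C(=O)Cc1c[nH]c2ccccc12 | intermediate
12 | lithium (1Z)-1-(1H-indol-3-yl)-3-methoxy-3-oxoprop-1-en-2-olate | [Li+].[O-]/C(=C\c1c[nH]c2ccccc12)C(=O)OC | intermediate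
13 | methyl 3-(1H-indol-3-yl)-6-[7-(3-methylbut-2-en-1-yl)-1H-indol-3-yl]-2,4,5-trioxohexanoate (racemic, enolised) | COC(=O)C(=O)C(c1c[nH]c2ccccc12)C(=O)C(=O)Cc1c[nH]c2c(CC=C(C)C)cccc12 | intermediate
14 | 2,5-dihydroxy-3-(1H-indol-3-yl)-6-[7-(3-methylbut-2-en-1-yl)-1H-indol-3-yl]cyclohexa-2,5-diene-1,4-dione | OC1=C(c2c[nH]c3ccccc23)C(=O)C(O)=C(c2c[nH]c3c(CC=C(C)C)cccc23)C1=O | intermediate
15 | 3-(1H-indol-3-yl)-2,5-dimethoxy-6-[7-(3-methylbut-2-en-1-yl)-1H-indol-3-yl]cyclohexa-2,5-diene-1,4-dione | COC1=C(c2c[nH]c3ccccc23)C(=O)C(OC)=C(c2c[nH]c3c(CC=C(C)C)cccc23)C1=O | target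

## Step count and least certain steps

Total: 8 steps. Longest linear sequence: 5 steps (1, 2, 5, 7, 8) from 7-bromo-1H-indole.

**Step 7 (key step, proposed new method).** The most likely failure is kinetic O-acylation of the ambident enolate 12 without later O-to-C acyl transfer. Methoxide in the second stage would then cleave the enol ester into two free keto esters, and their dimerisation would be statistical. Competing N-acylation of an indole and sluggish Dieckmann closure onto the enolate-conjugated ester are lesser concerns. A magnesium counter-ion (MgBr2·OEt2 added to 12) would be tried first to favour attack at carbon.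

The fallback uses known chemistry and sets out from 2:
- Indole is added to commercial 2,5-dibromo-1,4-benzoquinone in acetic acid and the adduct is re-oxidised with DDQ to give 2,5-dibromo-3-(1H-indol-3-yl)cyclohexa-2,5-diene-1,4-dione F1.
- The same addition and re-oxidation with 2 gives 2,5-dibromo-3-(1H-indol-3-yl)-6-[7-(3-methylbut-2-en-1-yl)-1H-indol-3-yl]cyclohexa-2,5-diene-1,4-dione F2.
- Hydrolysis of both vinylogous acyl bromides with NaOH in aqueous methanol returns to the route at 14.

**Step 5.** Olefination of the electron-rich, N–H-bearing aldehyde 4 may be slow enough that the ylide decomposes or the lactone opens on prolonged heating. The fallback changes the C=C-forming reaction and sets out from 4: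
- N-acylation with Boc2O and DMAP gives tert-butyl 3-formyl-7-(3-methylbut-2-en-1-yl)-1H-indole-1-carboxylate F3, a far better electrophile.
- Aldol addition of the lithium enolate of 5 (LiN(iPr)2, THF, −78 °C) gives tert-butyl 3-[(2,2-dimethyl-5-oxo-1,3-dioxolan-4-yl)(hydroxy)methyl]-7-(3-methylbut-2-en-1-yl)-1H-indole-1-carboxylate F4.
- Mesylation and elimination (MsCl, Et3N) give tert-butyl 3-[(Z)-(2,2-dimethyl-5-oxo-1,3-dioxolan-4-ylidene)methyl]-7-(3-methylbut-2-en-1-yl)-1H-indole-1-carboxylate F5.
- F5 takes the place of 9 in step 7, where the methoxide stage also removes the carbamate, so the route is rejoined at 14.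

**Step 1.** Reductive elimination from the tertiary terminus of the allylpalladium intermediate would leak to the 1,1-dimethylallyl isomer, which is hard to separate; protodestannylation is the other loss. The fallback removes the regiochemical question and sets out from 1: Stille coupling with allyltributylstannane gives 7-(prop-2-en-1-yl)-1H-indole F6, and cross-metathesis with 2-methyl-2-butene (second-generation Grubbs catalyst, (H2IMes)(PCy3)Cl2Ru=CHPh) returns to the route at 2.

**Step 8.** Alkylation of the ambident dioxido-quinone on the other oxygen would give ortho-quinone ether isomers, and the second methylation may stall. The fallback replaces O-alkylation by addition–elimination at carbon and sets out from 14: oxalyl chloride with catalytic DMF in CH2Cl2 at 0 °C gives 2,5-dichloro-3-(1H-indol-3-yl)-6-[7-(3-methylbut-2-en-1-yl)-1H-indol-3-yl]cyclohexa-2,5-diene-1,4-dione F7 (the quinone-conjugated indoles are deactivated towards the reagent), and NaOMe in methanol at 0 °C displaces both chlorides to give 15.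

## Further compounds

F1 | step 7 | 2,5-dibromo-3-(1H-indol-3-yl)cyclohexa-2,5-diene-1,4-dione | O=C1C(Br)=C(c2c[nH]c3ccccc23)C(=O)C(Br)=C1
F2 | step 7 | 2,5-dibromo-3-(1H-indol-3-yl)-6-[7-(3-methylbut-2-en-1-yl)-1H-indol-3-yl]cyclohexa-2,5-diene-1,4-dione | O=C1C(Br)=C(c2c[nH]c3ccccc23)C(=O)C(Br)=C1c1c[nH]c2c(CC=C(C)C)cccc12
F3 | step 5 | tert-butyl 3-formyl-7-(3-methylbut-2-en-1-yl)-1H-indole-1-carboxylate | CC(C)=CCc1cccc2c(C=O)cn(C(=O)OC(C)(C)C)c12
F4 | step 5 | tert-butyl 3-[(2,2-dimethyl-5-oxo-1,3-dioxolan-4-yl)(hydroxy)methyl]-7-(3-methylbut-2-en-1-yl)-1H-indole-1-carboxylate (mixture of diastereomers) | CC(C)=CCc1cccc2c(C(O)C3OC(C)(C)OC3=O)cn(C(=O)OC(C)(C)C)c12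
F5 | step 5 | tert-butyl 3-[(Z)-(2,2-dimethyl-5-oxo-1,3-dioxolan-4-ylidene)methyl]-7-(3-methylbut-2-en-1-yl)-1H-indole-1-carboxylate | CC1(C)OC(=O)/C(O1)=C/c1cn(C(=O)OC(C)(C)C)c2c(CC=C(C)C)cccc12
F6 | step 1 | 7-(prop-2-en-1-yl)-1H-indole | C=CCc1cccc2cc[nH]c12
F7 | step 8 | 2,5-dichloro-3-(1H-indol-3-yl)-6-[7-(3-methylbut-2-en-1-yl)-1H-indol-3-yl]cyclohexa-2,5-diene-1,4-dione | O=C1C(Cl)=C(c2c[nH]c3ccccc23)C(=O)C(Cl)=C1c1c[nH]c2c(CC=C(C)C)cccc12
A1 | alternative 1 | 2,5-dichloro-3-(1H-indol-3-yl)cyclohexa-2,5-diene-1,4-dione | O=C1C(Cl)=C(c2c[nH]c3ccccc23)C(=O)C(Cl)=C1
A2 | alternative 2 | 1-(1H-indol-3-yl)-4-[7-(3-methylbut-2-en-1-yl)-1H-indol-3-yl]butane-2,3-dione | O=C(Cc1c[nH]c2ccccc12)C(=O)Cc1c[nH]c2c(CC=C(C)C)cccc12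
A3 | alternative 3 | 4-hydroxy-2-methoxy-4-({7-(3-methylbut-2-en-1-yl)-1-[tri(propan-2-yl)silyl]-1H-indol-3-yl}ethynyl)-3-{1-[tri(propan-2-yl)silyl]-1H-indol-3-yl}cyclobut-2-en-1-one (racemic) | COC1=C(c2cn([Si](C(C)C)(C(C)C)C(C)C)c3ccccc23)C(O)(C#Cc2cn([Si](C(C)C)(C(C)C)C(C)C)c3c(CC=C(C)C)cccc23)C1=O
A4 | alternative 3 | 2-methoxy-6-{7-(3-methylbut-2-en-1-yl)-1-[tri(propan-2-yl)silyl]-1H-indol-3-yl}-3-{1-[tri(propan-2-yl)silyl]-1H-indol-3-yl}cyclohexa-2,5-diene-1,4-dione | COC1=C(c2cn([Si](C(C)C)(C(C)C)C(C)C)c3ccccc23)C(=O)C=C(c2cn([Si](C(C)C)(C(C)C)C(C)C)c3c(CC=C(C)C)cccc23)C1=O
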